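## Retrosynthetic overview

1. The chain is cut at C11'=C12' and C11=C12 (two Wittig reactions, C15 + C10 + C15). The β-ring half carries the palmitate and the ε-ring half a silyl-protected 3'-OH, which is what tells the two hydroxyls apart.
2. The β-ring is not built: it comes from (4R,6R)-actinol (source of C3) and is joined to the chain at C6–C7 by enol triflate formation and Stille coupling.
3. The ε-ring is the only ring formed in the route (step 3). The allylic alcohol C3'(OH)–C4'=C5' goes back to the enone and then to a [4+2] adduct. The bonds C1'–C2' and C5'–C6' are made together from a C2'–C5' 4-methoxy-2-silyloxypentadiene and a C1'=C6' 3-methylbut-2-enoyl imide with a chiral oxazolidinone on C7'.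
4. Enabling feature: the ε-ring is a 4-substituted 3,5,5-trimethylcyclohex-2-en-1-ol. Its C3' oxygen, C4'=C5' double bond and C5' methyl are the retron of a 1-alkoxy-3-silyloxy-diene cycloaddition/elimination. The gem-dimethyl carbon C1' next to the methine C6' that bears C7' is an isopropylidene acceptor.
5. Stereocentres: C6' from the auxiliary in the key step, C3' by hydride delivery controlled by C6' and the C1' methyls, C3 from the chiral pool.

Key step: step 3

Assumption (remark on the chemistry): the olefinations are taken to give, after the usual thermal equilibration of carotenoid polyenes, the all-E chain; phosphonate 12 and dialdehyde 25 are used as their all-E isomers.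

## Route

Step 1
Reactants: 1 (E)-4-methoxypent-3-en-2-one
Product: 2 (3E)-4-methoxy-2-(trimethylsilyloxy)penta-1,3-diene
Conditions: LiN(i-Pr)2, THF, −78 °C; Me3SiCl, −78 °C to rt
Reagents that add atoms: chlorotrimethylsilane, C[Si](C)(C)Cl
Why: Kinetic deprotonation of the vinylogous ester at the α'-methyl group and O-silylation (silyl enol ether formation) should give the cross-conjugated 1-alkoxy-3-silyloxy diene; no stereocentre is formed and the enol ether geometry is irrelevant because that carbon becomes sp2 again in the enone.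

Step 2
Reactants: 3 (4S)-4-benzyl-1,3-oxazolidin-2-one; 4 3-methylbut-2-enoyl chloride
Product: 5 (4S)-4-benzyl-3-(3-methylbut-2-enoyl)-1,3-oxazolidin-2-one
Conditions: n-BuLi, THF, −78 °C; then 4, −78 to 0 °C
Reagents that add atoms: none
Why: N-acylation of the lithiated oxazolidinone with the acid chloride is the standard preparation of N-enoyl imides and installs the auxiliary that will control C6'.

Step 3
Reactants: 2 (3E)-4-methoxy-2-(trimethylsilyloxy)penta-1,3-diene; 5 (4S)-4-benzyl-3-(3-methylbut-2-enoyl)-1,3-oxazolidin-2-one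
Product: 7 (4S)-4-benzyl-3-[(1R)-2,6,6-trimethyl-4-oxocyclohex-2-ene-1-carbonyl]-1,3-oxazolidin-2-one, via cycloadduct silyl enol ether 6 (not isolated)
Conditions: Me2AlCl (1.5 equiv), CH2Cl2, −78 to −30 °C; then 1 M HCl, THF, 0 °C
Reagents that add atoms: none
Why: Proposed new method: Me2AlCl turns imide 5 into a cationic, chelated s-cis complex whose β-carbon (future C1') is attacked by the unsubstituted CH2 terminus of diene 2 (future C2') in a Mukaiyama–Michael step, and the resulting chelated (Z)-aluminium enolate closes through C6' onto the methoxy-stabilised oxocarbenium carbon (future C5'), so that the C1'–C2' and C5'–C6' bonds arise in one operation as an asynchronous formal [4+2] cycloaddition (a concerted Diels–Alder path gives the same adduct 6). The closest known reaction types are the Lewis-acid-promoted Diels–Alder reaction of chiral N-enoyl oxazolidinones with acyclic dienes, the cycloaddition/elimination of 1-alkoxy-3-silyloxy dienes to cyclohexenones, and the Lewis-acid-promoted Diels–Alder and Mukaiyama–Michael reactions of β,β-dimethyl enones such as mesityl oxide; what is new is their combination on a β,β-disubstituted enoyl imide. The only ring formed, the six-membered ε-ring, closes in a 6-(enolexo)-exo-trig mode (enolate carbon C6' onto the exocyclic C=O+ of C5'). The only lasting stereocentre, C6', is set by the auxiliary: the benzyl group shields one face of the chelated α-carbon so that C5' bonds from the opposite face, which for the (S)-auxiliary corresponds to (R) at C6', while the transient C5' centre is erased when aqueous acid hydrolyses the silyl enol ether and eliminates methanol toward C4' to give the conjugated enone. The step needs regioselectivity (secured by the polarity match of the nucleophilic CH2 terminus with the electrophilic β-carbon, and sterically by the hindered diene terminus meeting the unsubstituted α-carbon), 1,4- over 1,2-addition (secured by bidentate chelation of the imide) and facial selectivity (auxiliary). The gem-dimethyl group that slows the first bond formation should speed the ring closure (Thorpe–Ingold effect).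

Step 4
Reactants: 7 (4S)-4-benzyl-3-[(1R)-2,6,6-trimethyl-4-oxocyclohex-2-ene-1-carbonyl]-1,3-oxazolidin-2-one
Product: 8 (4S)-4-benzyl-3-[(1R,4R)-4-hydroxy-2,6,6-trimethylcyclohex-2-ene-1-carbonyl]-1,3-oxazolidin-2-one
Conditions: LiBH(s-Bu)3 (L-Selectride, 1.1 equiv), THF, −78 °C; aq. NH4Cl
Reagents that add atoms: none
Why: The β,β-disubstituted enone should undergo 1,2-reduction by the bulky hydride (the imide carbonyls are inert at this temperature), and with the C6' acyl group pseudo-axial the hydride is expected to enter anti to the pseudo-axial C1' methyl group, that is on the face of the acyl group, which sets C3' as (R) with the hydroxyl trans to C7' (substrate-controlled ketone reduction).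

Step 5
Reactants: 8 (4S)-4-benzyl-3-[(1R,4R)-4-hydroxy-2,6,6-trimethylcyclohex-2-ene-1-carbonyl]-1,3-oxazolidin-2-one
Product: 9 (4S)-4-benzyl-3-[(1R,4R)-4-(tert-butyldimethylsilyloxy)-2,6,6-trimethylcyclohex-2-ene-1-carbonyl]-1,3-oxazolidin-2-one
Conditions: t-BuMe2SiCl, imidazole, DMF, rt
Reagents that add atoms: tert-butyldimethylsilyl chloride, CC(C)(C)[Si](C)(C)Cl
Why: Silylation of the secondary allylic alcohol protects the acid-sensitive 3'-hydroxyl for the chain-building steps and keeps it distinct from the β-ring hydroxyl.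

Step 6
Reactants: 9 (4S)-4-benzyl-3-[(1R,4R)-4-(tert-butyldimethylsilyloxy)-2,6,6-trimethylcyclohex-2-ene-1-carbonyl]-1,3-oxazolidin-2-one
Product: 10 [(1R,4R)-4-(tert-butyldimethylsilyloxy)-2,6,6-trimethylcyclohex-2-en-1-yl]methanol
Conditions: LiBH4, MeOH (1 equiv), Et2O, 0 °C
Reagents that add atoms: none
Why: Reductive cleavage of the auxiliary by hydride attack at the exocyclic imide carbonyl should release the primary alcohol (C7') and the recyclable oxazolidinone without touching C6' or the silyl ether.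

Step 7
Reactants: 10 [(1R,4R)-4-(tert-butyldimethylsilyloxy)-2,6,6-trimethylcyclohex-2-en-1-yl]methanol
Product: 11 (1R,4R)-4-(tert-butyldimethylsilyloxy)-2,6,6-trimethylcyclohex-2-ene-1-carbaldehyde
Conditions: Dess–Martin periodinane, NaHCO3, CH2Cl2, 0 °C; used at once
Reagents that add atoms: none
Why: Dess–Martin oxidation under buffered, non-basic conditions should give the α-branched β,γ-unsaturated aldehyde without enolisation, so that the C6' configuration is kept.

Step 8
Reactants: 11 (1R,4R)-4-(tert-butyldimethylsilyloxy)-2,6,6-trimethylcyclohex-2-ene-1-carbaldehyde; 12 ethyl (2E)-4-(diethoxyphosphoryl)-3-methylbut-2-enoate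
Product: 13 ethyl (2E,4E)-5-[(1R,4R)-4-(tert-butyldimethylsilyloxy)-2,6,6-trimethylcyclohex-2-en-1-yl]-3-methylpenta-2,4-dienoate
Conditions: 12, LiN(SiMe3)2, THF, −78 °C; then 11, −78 to 0 °C
Reagents that add atoms: none
Why: Horner–Wadsworth–Emmons olefination with the stabilised, weakly basic phosphonate anion added at low temperature should form the (7'E) double bond and bring in the (9'E) trisubstituted double bond already present in 12.

Step 9
Reactants: 13 ethyl (2E,4E)-5-[(1R,4R)-4-(tert-butyldimethylsilyloxy)-2,6,6-trimethylcyclohex-2-en-1-yl]-3-methylpenta-2,4-dienoate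
Product: 14 (2E,4E)-5-[(1R,4R)-4-(tert-butyldimethylsilyloxy)-2,6,6-trimethylcyclohex-2-en-1-yl]-3-methylpenta-2,4-dien-1-ol
Conditions: (i-Bu)2AlH (2.2 equiv), CH2Cl2, −78 °C; aq. KNaC4H4O6
Reagents that add atoms: none
Why: 1,2-reduction of the dienoate (ester reduction with an aluminium hydride) should give the dienylic alcohol and leave the silyl ether and the double bonds alone.

Step 10
Reactants: 14 (2E,4E)-5-[(1R,4R)-4-(tert-butyldimethylsilyloxy)-2,6,6-trimethylcyclohex-2-en-1-yl]-3-methylpenta-2,4-dien-1-ol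
Product: 16 {(2E,4E)-5-[(1R,4R)-4-(tert-butyldimethylsilyloxy)-2,6,6-trimethylcyclohex-2-en-1-yl]-3-methylpenta-2,4-dien-1-yl}triphenylphosphonium bromide, via allylic bromide 15 (not isolated)
Conditions: CBr4, PPh3 (1.1 equiv), CH2Cl2, −20 °C; then PPh3 (1.2 equiv), rt, dark
Reagents that add atoms: carbon tetrabromide, BrC(Br)(Br)Br; triphenylphosphine, c1ccc(cc1)P(c1ccccc1)c1ccccc1
Why: Appel bromination of the primary dienylic alcohol under neutral conditions, chosen so that the acid-labile allylic silyl ether survives, is followed by SN2 quaternisation of PPh3 at the primary carbon.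

Step 11
Reactants: 17 (4R,6R)-4-hydroxy-2,2,6-trimethylcyclohexan-1-one (actinol)
Product: 18 (4R,6R)-4-(tert-butyldimethylsilyloxy)-2,2,6-trimethylcyclohexan-1-one
Conditions: t-BuMe2SiCl, imidazole, DMF, rt
Reagents that add atoms: tert-butyldimethylsilyl chloride, CC(C)(C)[Si](C)(C)Cl
Why: Silylation masks the hydroxyl of the chiral-pool ketone for the strongly basic enolisation that follows; C4, the future C3, is untouched.

Step 12
Reactants: 18 (4R,6R)-4-(tert-butyldimethylsilyloxy)-2,2,6-trimethylcyclohexan-1-one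
Product: 19 (4R)-4-(tert-butyldimethylsilyloxy)-2,6,6-trimethylcyclohex-1-en-1-yl trifluoromethanesulfonate
Conditions: LiN(i-Pr)2, THF, −78 to 0 °C; PhNTf2, 0 °C to rt
Reagents that add atoms: N-phenylbis(trifluoromethanesulfonimide), O=S(=O)(N(c1ccccc1)S(=O)(=O)C(F)(F)F)C(F)(F)F
Why: The ketone can enolise only toward C6, so deprotonation and O-sulfonylation (enol triflate formation) should give the single tetrasubstituted enol triflate, removing the C6 stereocentre on purpose.

Step 13
Reactants: 20 (2E)-3-methylpent-2-en-4-yn-1-ol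
Product: 21 (2E,4E)-3-methyl-5-(tributylstannyl)penta-2,4-dien-1-ol
Conditions: Bu3SnH, PdCl2(PPh3)2 (2 mol %), THF, 0 °C to rt
Reagents that add atoms: tributyltin hydride, CCCC[SnH](CCCC)CCCC
Why: Palladium-catalysed syn-hydrostannation of the terminal alkyne should place tin on the terminal carbon and give the (E)-alkenylstannane.

Step 14
Reactants: 19 (4R)-4-(tert-butyldimethylsilyloxy)-2,6,6-trimethylcyclohex-1-en-1-yl trifluoromethanesulfonate; 21 (2E,4E)-3-methyl-5-(tributylstannyl)penta-2,4-dien-1-ol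
Product: 22 (2E,4E)-5-[(4R)-4-(tert-butyldimethylsilyloxy)-2,6,6-trimethylcyclohex-1-en-1-yl]-3-methylpenta-2,4-dien-1-ol
Conditions: Pd2(dba)3 (2.5 mol %), AsPh3 (20 mol %), NMP, 60 °C
Reagents that add atoms: none
Why: Stille coupling (oxidative addition of zerovalent palladium to the hindered cyclohexenyl triflate, transmetalation, reductive elimination) should form the C6–C7 bond with retention of both alkene geometries and tolerate the free primary hydroxyl.

Step 15
Reactants: 22 (2E,4E)-5-[(4R)-4-(tert-butyldimethylsilyloxy)-2,6,6-trimethylcyclohex-1-en-1-yl]-3-methylpenta-2,4-dien-1-ol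
Product: 24 {(2E,4E)-5-[(4R)-4-hydroxy-2,6,6-trimethylcyclohex-1-en-1-yl]-3-methylpenta-2,4-dien-1-yl}triphenylphosphonium bromide, via silyl-protected phosphonium salt 23 (not isolated)
Conditions: PPh3·HBr (1.3 equiv), MeOH/CH2Cl2, rt
Reagents that add atoms: triphenylphosphine hydrobromide, [Br-].[PH+](c1ccccc1)(c1ccccc1)c1ccccc1
Why: Ionisation of the dienylic alcohol by HBr and capture of the pentadienyl cation by PPh3 at the primary terminus should give the C15 phosphonium salt, and the same acidic methanol cleaves the silyl ether (acid-catalysed methanolysis), freeing the C3 hydroxyl for later acylation.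

Step 16
Reactants: 24 {(2E,4E)-5-[(4R)-4-hydroxy-2,6,6-trimethylcyclohex-1-en-1-yl]-3-methylpenta-2,4-dien-1-yl}triphenylphosphonium bromide; 25 (2E,4E,6E)-2,7-dimethylocta-2,4,6-trienedial
Product: 26 (3R)-3-hydroxy-12'-apo-β-caroten-12'-al
Conditions: 25 (2.5 equiv), 1,2-epoxybutane, EtOH, reflux
Reagents that add atoms: none
Why: Wittig reaction under neutral conditions (bromide opens the epoxide to the alkoxide base) with an excess of the symmetrical dialdehyde should give mono-olefination at C11=C12, and any (11Z) isomer equilibrates to (E) on heating.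

Step 17
Reactants: 26 (3R)-3-hydroxy-12'-apo-β-caroten-12'-al; 27 hexadecanoyl chloride
Product: 28 (3R)-3-(hexadecanoyloxy)-12'-apo-β-caroten-12'-al
Conditions: pyridine, DMAP (cat.), CH2Cl2, 0 °C to rt
Reagents that add atoms: none
Why: DMAP-catalysed esterification of the only hydroxyl group present fixes the palmitate on O3 of the β-ring before the ε-ring hydroxyl enters the molecule.

Step 18
Reactants: 16 {(2E,4E)-5-[(1R,4R)-4-(tert-butyldimethylsilyloxy)-2,6,6-trimethylcyclohex-2-en-1-yl]-3-methylpenta-2,4-dien-1-yl}triphenylphosphonium bromide; 28 (3R)-3-(hexadecanoyloxy)-12'-apo-β-caroten-12'-al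
Product: 29 (3R,3'R,6'R)-3'-(tert-butyldimethylsilyloxy)-β,ε-caroten-3-yl hexadecanoate
Conditions: 1,2-epoxybutane, reflux, argon, dark; then n-heptane, 80 °C
Reagents that add atoms: none
Why: Wittig reaction under neutral, non-nucleophilic conditions that spare the ester and the silyl ether should join C11' to C12', and heating equilibrates the new double bond to (E).

Step 19
Reactants: 29 (3R,3'R,6'R)-3'-(tert-butyldimethylsilyloxy)-β,ε-caroten-3-yl hexadecanoate
Product: 30 (3R,3'R,6'R)-3'-hydroxy-β,ε-caroten-3-yl hexadecanoate (lutein 3-O-palmitate, CNP0192969.1)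
Conditions: HF·pyridine, pyridine, THF, 0 °C to rt, dark
Reagents that add atoms: none
Why: Fluoride cleavage of the secondary silyl ether under pyridine-buffered conditions (desilylation) should free the acid-sensitive allylic 3'-hydroxyl without touching the palmitate or the polyene.

## Compound list

1 | (E)-4-methoxypent-3-en-2-one | CC(=O)/C=C(\C)OC | starting material
2 | (3E)-4-methoxy-2-(trimethylsilyloxy)penta-1,3-diene | C=C(O[Si](C)(C)C)/C=C(\C)OC | intermediate
3 | (4S)-4-benzyl-1,3-oxazolidin-2-one | O=C1N[C@@H](Cc2ccccc2)CO1 | starting material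
4 | 3-methylbut-2-enoyl chloride | CC(C)=CC(Cl)=O | starting material
5 | (4S)-4-benzyl-3-(3-methylbut-2-enoyl)-1,3-oxazolidin-2-one | CC(C)=CC(=O)N1[C@@H](Cc2ccccc2)COC1=O | intermediate
6 | cycloadduct silyl enol ether, (4S)-4-benzyl-3-[(1R)-2-methoxy-2,6,6-trimethyl-4-(trimethylsilyloxy)cyclohex-3-ene-1-carbonyl]-1,3-oxazolidin-2-one (both C2 epimers) | O=C(N1[C@@H](Cc2ccccc2)COC1=O)[C@H]3C(C)(OC)C=C(O[Si](C)(C)C)CC3(C)C | intermediate
7 | (4S)-4-benzyl-3-[(1R)-2,6,6-trimethyl-4-oxocyclohex-2-ene-1-carbonyl]-1,3-oxazolidin-2-one | O=C(N1[C@@H](Cc2ccccc2)COC1=O)[C@H]3C(C)=CC(=O)CC3(C)C | intermediate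
8 | (4S)-4-benzyl-3-[(1R,4R)-4-hydroxy-2,6,6-trimethylcyclohex-2-ene-1-carbonyl]-1,3-oxazolidin-2-one | O=C(N1[C@@H](Cc2ccccc2)COC1=O)[C@H]3C(C)=C[C@H](O)CC3(C)C | intermediate
9 | (4S)-4-benzyl-3-[(1R,4R)-4-(tert-butyldimethylsilyloxy)-2,6,6-trimethylcyclohex-2-ene-1-carbonyl]-1,3-oxazolidin-2-one | O=C(N1[C@@H](Cc2ccccc2)COC1=O)[C@H]3C(C)=C[C@H](O[Si](C)(C)C(C)(C)C)CC3(C)C | intermediate
10 | [(1R,4R)-4-(tert-butyldimethylsilyloxy)-2,6,6-trimethylcyclohex-2-en-1-yl]methanol | OC[C@H]1C(C)=C[C@H](O[Si](C)(C)C(C)(C)C)CC1(C)C | intermediate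
11 | (1R,4R)-4-(tert-butyldimethylsilyloxy)-2,6,6-trimethylcyclohex-2-ene-1-carbaldehyde | O=C[C@H]1C(C)=C[C@H](O[Si](C)(C)C(C)(C)C)CC1(C)C | intermediate
12 | ethyl (2E)-4-(diethoxyphosphoryl)-3-methylbut-2-enoate | CCOC(=O)/C=C(\C)CP(=O)(OCC)OCC | starting material
13 | ethyl (2E,4E)-5-[(1R,4R)-4-(tert-butyldimethylsilyloxy)-2,6,6-trimethylcyclohex-2-en-1-yl]-3-methylpenta-2,4-dienoate | CCOC(=O)/C=C(C)/C=C/[C@H]1C(C)=C[C@H](O[Si](C)(C)C(C)(C)C)CC1(C)C | intermediate
14 | (2E,4E)-5-[(1R,4R)-4-(tert-butyldimethylsilyloxy)-2,6,6-trimethylcyclohex-2-en-1-yl]-3-methylpenta-2,4-dien-1-ol | OC/C=C(C)/C=C/[C@H]1C(C)=C[C@H](O[Si](C)(C)C(C)(C)C)CC1(C)C | intermediate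
15 | allylic bromide, tert-butyl{[(1R,4R)-4-[(1E,3E)-5-bromo-3-methylpenta-1,3-dien-1-yl]-3,5,5-trimethylcyclohex-2-en-1-yl]oxy}dimethylsilane | BrC/C=C(C)/C=C/[C@H]1C(C)=C[C@H](O[Si](C)(C)C(C)(C)C)CC1(C)C | intermediate
16 | {(2E,4E)-5-[(1R,4R)-4-(tert-butyldimethylsilyloxy)-2,6,6-trimethylcyclohex-2-en-1-yl]-3-methylpenta-2,4-dien-1-yl}triphenylphosphonium bromide | [Br-].c1ccccc1[P+](c1ccccc1)(c1ccccc1)C/C=C(C)/C=C/[C@H]1C(C)=C[C@H](O[Si](C)(C)C(C)(C)C)CC1(C)C | intermediate
17 | (4R,6R)-4-hydroxy-2,2,6-trimethylcyclohexan-1-one (actinol) | O[C@@H]1C[C@@H](C)C(=O)C(C)(C)C1 | starting material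
18 | (4R,6R)-4-(tert-butyldimethylsilyloxy)-2,2,6-trimethylcyclohexan-1-one | CC(C)(C)[Si](C)(C)O[C@@H]1C[C@@H](C)C(=O)C(C)(C)C1 | intermediate
19 | (4R)-4-(tert-butyldimethylsilyloxy)-2,6,6-trimethylcyclohex-1-en-1-yl trifluoromethanesulfonate | CC(C)(C)[Si](C)(C)O[C@@H]1CC(C)=C(OS(=O)(=O)C(F)(F)F)C(C)(C)C1 | intermediate
20 | (2E)-3-methylpent-2-en-4-yn-1-ol | OC/C=C(C)/C#C | starting material
21 | (2E,4E)-3-methyl-5-(tributylstannyl)penta-2,4-dien-1-ol | OC/C=C(C)/C=C/[Sn](CCCC)(CCCC)CCCC | intermediate
22 | (2E,4E)-5-[(4R)-4-(tert-butyldimethylsilyloxy)-2,6,6-trimethylcyclohex-1-en-1-yl]-3-methylpenta-2,4-dien-1-ol | CC(C)(C)[Si](C)(C)O[C@@H]1CC(C)=C(/C=C/C(C)=C/CO)C(C)(C)C1 | intermediate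
23 | silyl-protected phosphonium salt, {(2E,4E)-5-[(4R)-4-(tert-butyldimethylsilyloxy)-2,6,6-trimethylcyclohex-1-en-1-yl]-3-methylpenta-2,4-dien-1-yl}triphenylphosphonium bromide | [Br-].CC(C)(C)[Si](C)(C)O[C@@H]1CC(C)=C(/C=C/C(C)=C/C[P+](c2ccccc2)(c2ccccc2)c2ccccc2)C(C)(C)C1 | intermediate
24 | {(2E,4E)-5-[(4R)-4-hydroxy-2,6,6-trimethylcyclohex-1-en-1-yl]-3-methylpenta-2,4-dien-1-yl}triphenylphosphonium bromide | [Br-].O[C@@H]1CC(C)=C(/C=C/C(C)=C/C[P+](c2ccccc2)(c2ccccc2)c2ccccc2)C(C)(C)C1 | intermediate
25 | (2E,4E,6E)-2,7-dimethylocta-2,4,6-trienedial | O=C/C(C)=C/C=C/C=C(C)/C=O | starting material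
26 | (3R)-3-hydroxy-12'-apo-β-caroten-12'-al | O[C@@H]1CC(C)=C(/C=C/C(C)=C/C=C/C(C)=C/C=C/C=C(C)/C=O)C(C)(C)C1 | intermediate
27 | hexadecanoyl chloride (palmitoyl chloride) | CCCCCCCCCCCCCCCC(Cl)=O | starting material
28 | (3R)-3-(hexadecanoyloxy)-12'-apo-β-caroten-12'-al | CCCCCCCCCCCCCCCC(=O)O[C@@H]1CC(C)=C(/C=C/C(C)=C/C=C/C(C)=C/C=C/C=C(C)/C=O)C(C)(C)C1 | intermediate
29 | (3R,3'R,6'R)-3'-(tert-butyldimethylsilyloxy)-β,ε-caroten-3-yl hexadecanoate | CCCCCCCCCCCCCCCC(=O)O[C@@H]1CC(C)=C(/C=C/C(C)=C/C=C/C(C)=C/C=C/C=C(C)/C=C/C=C(C)/C=C/[C@H]2C(C)=C[C@H](O[Si](C)(C)C(C)(C)C)CC2(C)C)C(C)(C)C1 | intermediate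
30 | (3R,3'R,6'R)-3'-hydroxy-β,ε-caroten-3-yl hexadecanoate (CNP0192969.1) | CCCCCCCCCCCCCCCC(=O)O[C@@H]1CC(C)=C(/C=C/C(C)=C/C=C/C(C)=C/C=C/C=C(C)/C=C/C=C(C)/C=C/[C@H]2C(C)=C[C@H](O)CC2(C)C)C(C)(C)C1 | target

## Step count and risks

Total step count: 19 (ε-ring branch steps 1–10, β-ring branch steps 11–17, union and deprotection steps 18–19).
Longest linear sequence: 11 steps (1, 3–10, 18, 19).

Steps most likely to fail:

1. Step 3 (proposed new method). Bond formation at the fully substituted β-carbon may be too slow, so that the diene is lost to Lewis-acid-induced desilylation or oligomerisation. The sequence may also stop after the first bond without ring closure, or the facial control may erode. The fallback uses known chemistry, sets out from auxiliary 3 and returns to the route at 7. The racemic ring is made by the classical acid-mediated Michael addition/aldol condensation of mesityl oxide with ethyl acetoacetate (ZnCl2, toluene, reflux, water separator), which closes the ring through other bonds and should give ethyl (±)-2,6,6-trimethyl-4-oxocyclohex-2-ene-1-carboxylate F1. Saponification (LiOH, THF/H2O, 0 °C to rt, then acidification) gives (±)-2,6,6-trimethyl-4-oxocyclohex-2-ene-1-carboxylic acid F2. F2 is activated as the mixed pivalic anhydride F3 (t-BuCOCl, Et3N, THF, −20 °C) and used to acylate lithiated 3 (n-BuLi, THF, −78 °C). The two diastereomeric imides, 7 and its (1S)-epimer (4S)-4-benzyl-3-[(1S)-2,6,6-trimethyl-4-oxocyclohex-2-ene-1-carbonyl]-1,3-oxazolidin-2-one F4, are separated by chromatography or crystallisation. F4 can be re-equilibrated at its acidic ring position (DBU) and separated again.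

2. Step 4. Hydride may be delivered to the wrong face of the C3' carbonyl if the pseudo-axial preference of the C6' acyl group is weaker than assumed, or conjugate reduction may compete. The fallback sets out from 7 and returns at 8. Luche reduction (NaBH4, CeCl3·7H2O, MeOH, −40 °C), or the unwanted fraction of step 4, supplies the cis alcohol (4S)-4-benzyl-3-[(1R,4S)-4-hydroxy-2,6,6-trimethylcyclohex-2-ene-1-carbonyl]-1,3-oxazolidin-2-one F5. Mitsunobu inversion with chloroacetic acid (DIAD, PPh3, toluene, 0 °C) should give the (1R,4R)-chloroacetate F6. The chloroacetyl group is then removed under neutral conditions that spare the imide (thiourea, NaHCO3, EtOH, 50 °C) to give 8.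

3. Step 8. Aldehyde 11 may epimerise at C6' or its ring double bond may move into conjugation under the basic olefination conditions, and addition to the neopentyl-like carbonyl may be slow. The fallback sets out from 10 and returns at 13, and never passes through the aldehyde. Mitsunobu thioetherification of 10 with 1-phenyl-1H-tetrazole-5-thiol (DIAD, PPh3, THF, 0 °C) gives the tetrazolyl sulfide F7. Oxidation ((NH4)6Mo7O24·4H2O, H2O2, EtOH, 0 °C to rt) gives the tetrazolyl sulfone F8. Julia–Kocienski olefination of F8 with ethyl (2E)-3-methyl-4-oxobut-2-enoate (KN(SiMe3)2, DME, −60 °C to rt) forms the C7'=C8' bond from a carbanion on C7', which cannot epimerise C6', and gives 13.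

Further compounds
F1 | step 3 | ethyl (±)-2,6,6-trimethyl-4-oxocyclohex-2-ene-1-carboxylate | CCOC(=O)C1C(C)=CC(=O)CC1(C)C
F2 | step 3 | (±)-2,6,6-trimethyl-4-oxocyclohex-2-ene-1-carboxylic acid | OC(=O)C1C(C)=CC(=O)CC1(C)C
F3 | step 3 | (±)-2,2-dimethylpropanoic 2,6,6-trimethyl-4-oxocyclohex-2-ene-1-carboxylic anhydride | CC(C)(C)C(=O)OC(=O)C1C(C)=CC(=O)CC1(C)C
F4 | step 3 | (4S)-4-benzyl-3-[(1S)-2,6,6-trimethyl-4-oxocyclohex-2-ene-1-carbonyl]-1,3-oxazolidin-2-one | O=C(N1[C@@H](Cc2ccccc2)COC1=O)[C@@H]3C(C)=CC(=O)CC3(C)C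
F5 | step 4 | (4S)-4-benzyl-3-[(1R,4S)-4-hydroxy-2,6,6-trimethylcyclohex-2-ene-1-carbonyl]-1,3-oxazolidin-2-one | O=C(N1[C@@H](Cc2ccccc2)COC1=O)[C@H]3C(C)=C[C@@H](O)CC3(C)C
F6 | step 4 | (1R,4R)-4-{[(4S)-4-benzyl-2-oxo-1,3-oxazolidin-3-yl]carbonyl}-3,5,5-trimethylcyclohex-2-en-1-yl chloroacetate | O=C(N1[C@@H](Cc2ccccc2)COC1=O)[C@H]3C(C)=C[C@H](OC(=O)CCl)CC3(C)C
F7 | step 8 | 5-({[(1R,4R)-4-(tert-butyldimethylsilyloxy)-2,6,6-trimethylcyclohex-2-en-1-yl]methyl}sulfanyl)-1-phenyl-1H-tetrazole | c1ccccc1-n1nnnc1SC[C@H]1C(C)=C[C@H](O[Si](C)(C)C(C)(C)C)CC1(C)C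
F8 | step 8 | 5-({[(1R,4R)-4-(tert-butyldimethylsilyloxy)-2,6,6-trimethylcyclohex-2-en-1-yl]methyl}sulfonyl)-1-phenyl-1H-tetrazole | c1ccccc1-n1nnnc1S(=O)(=O)C[C@H]1C(C)=C[C@H](O[Si](C)(C)C(C)(C)C)CC1(C)C
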